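| flask | X | J | remark | time |
|---|---|---|---|---|
| eta | 0.017 M | 5 mM | run made earlier |  |
| epsilon | 0.074 M | 5 mM | run made earlier |  |
| Tuesday's | 0.050 M | 5.0 mM |  | 12 min |
| Saturday's | 0.012 M | 5.0 mM |  | 12 min |

| run | time / min | E / % | X / % |
|---|---|---|---|
| eta | 1.50 | 4.1 | 91.7 |
| eta | 3.00 | 7.7 | 79.1 |
| eta | 5.00 | 13.2 | 66.1 |
| eta | 6.00 | 15.9 | 59.7 |
| epsilon | 0.500 | 1.1 | 95.2 |
| epsilon | 1.00 | 3.2 | 91.4 |
| epsilon | 2.50 | 10.9 | 79.6 |
| epsilon | 6.00 | 29.4 | 50.0 |

(readings scatter by 1 percentage point)

- the average divides the monomer in chains by the number of chains begun, living and dead together
- the earlier runs do not show the number of chains; that part of a forecast is a guess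

1. which of the two ends with the longer chains by the average number of monomer units in a chain (chains begun, living or dead) ("neither" if they lie within 10%) (Tuesday's / Saturday's / neither)
2. average number of monomer units in a chain (chains begun, living or dead) at the end, Tuesday's
3. average number of monomer units in a chain (chains begun, living or dead) at the end, Saturday's

- Chains cannot be counted in these runs: E and X are read, the chains begun are not, and the length asked is E over those chains.

- A supposition gets round this. Epsilon shows E at 1.1% after 0.500 min and 29.4% after 6.00 min, an upturn that suggests J starting chains with X, one unit each, and living ends adding further X. Taking both steps as first order in [X], [X] cancels from their ratio. If no end is lost, the length follows the course of J. Let f be the share of J spent and w the logarithm of J charged over J left, so that w/ln(2) counts the half-lives of J. Then the length is one plus ρ(w/f minus one), with ρ the ratio of the two constants.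

- The start constant is read from the first epsilon reading, E as a share of the X charged, per minute, over [J], which gives 4.40 L mol⁻¹ min⁻¹. The objection is that this reading carries a scatter of 1 percentage point on 1.1%, so the two runs must test it.

- [X] falls at about 0.0860 min⁻¹ in eta and 0.116 min⁻¹ in epsilon, which gives w of 0.351 and 1.41 at the last readings. The E read there then gives ρ of 4.46 and 5.50. They stand a factor 1.23 apart, and their mean, 4.98, is the reading taken for the selectivity factor ρ, growth constant over start constant.

- By this reckoning Tuesday's, borrowing the fall of epsilon, reaches w of 1.43, which is 2.06 half-lives of J and a length of 5.38. By the same reckoning Saturday's, borrowing the fall of eta, reaches w of 0.395 and a length of 2.05.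

- The borrowed fall is open to doubt, but the fall of eta put into Tuesday's gives a length of 6.18, and in this reckoning Tuesday's stays longer than Saturday's.

- The forecast also names Tuesday's but stands higher than this reckoning, at 15 and 6, adding “Chain counts are a guess”.

- Tuesday's ends at an average of 6.08 units per chain and Saturday's at an average of 2.22, with 28% of the J charged to Tuesday's left after 12 min.

    X + D → E + D, rate k1*[D]*[X] (k = 24.9 L mol⁻¹ min⁻¹)
    X + J → D + E (k = 3.80 L mol⁻¹ min⁻¹)
    X → Z (k = 0.0486 min⁻¹)

- Put into the rule with ρ of 4.98, the J left in Tuesday's gives 4.82 against the 6.08 found. Saturday's flask charged instead with 0.030 M of X keeps 44% of its J, for which the rule gives 3.32, and that flask ends at an average of 4.03 units per chain.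

(All runs were computed with constants of no real substance, noise included.)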